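(The data are calculated for an exercise; the scatter is artificial.)

1. Look for a ratio, target formed per partner used, and read the new flasks through it; the flasks, the earlier runs and the questions stand here.

| flask | substrate | partner | temperature | remark | time |
|---|---|---|---|---|---|
| violet | 0.013 M | 0.020 M | 68 °C | run made earlier |  |
| green | 0.030 M | 0.020 M | 84 °C | run made earlier |  |
| oak | 0.020 M | 0.0200 M | 60 °C |  | 6.0 min |
| alder | 0.020 M | 0.0200 M | 90 °C |  | 6.0 min |
| maple | 0.020 M | 0.0200 M |  | at 90 °C until 3.0 min, from then on at 60 °C | 6.0 min |

violet run (percent of the substrate charged)

| time / min | target / % | substrate / % |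
|---|---|---|
| 1.00 | 23.4 | 4.4 |
| 2.00 | 23.6 | 0.3 |
| 3.00 | 24.6 | 0 |
| 4.00 | 25.6 | 0.2 |
| 5.00 | 22.7 | 0 |
| 6.00 | 24.8 | 0 |

green run (percent of the substrate charged)

| time / s | target / % | substrate / % |
|---|---|---|
| 20.0 | 15.4 | 35.8 |
| 40.0 | 13.8 | 31.2 |
| 60.0 | 15.4 | 33.4 |
| 80.0 | 16.6 | 34.2 |
| 90.0 | 16.1 | 31.6 |
| 120 | 15.9 | 33.9 |

(each reading ± 1 percentage point)

* which flask leads in amount of target, in percent of the substrate charged ("all alike" within 1.5 percentage points) (oak / alder / maple / all alike)
* how much target is there at the end, in percent of the substrate charged: oak
* how much target is there at the end, in percent of the substrate charged: alder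
* how much target is there at the end, in percent of the substrate charged: maple

- the analysis behind the earlier runs scatters by 1 percentage point, standard deviation

2. Average the green readings: substrate holds at 33.4 %, so 0.0200 M has been used, which matches the 0.020 M of partner charged; read this as one partner used per substrate, with partner the limiting reagent in green.

3. Write the balance of partner: partner used equals substrate used, and target is a fixed fraction of partner used, if that fraction holds from run to run.

4. Test that fraction on both runs. In violet, where substrate reads 0.3 % at 2.00 min, the target readings from then on average 24.3 % of the substrate charged, while green gives 23.3 % of the substrate used. These differ by 1.00 percentage point, about one reading's scatter, so take their mean, 23.8 %, as the target share: target formed per partner used, a selectivity read from these readings.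

5. Turn to the new flasks, where equal charges make [substrate] and [partner] fall together, so the fraction used is kct/(1+kct), with c the starting [substrate] and k the total second-order constant. Integrating violet's reading at 1.00 min with its unequal charges gives k = 307 M⁻¹ min⁻¹ at 68 °C.

6. Take half of that k as my cautious value for oak at 60 °C: kct is 18.4, the fraction used 94.9 %, and target 22.6 %. The ceiling at full use is the share itself, and the gap of 1.2 points is smaller than the margin. Alder and maple start at 90 °C, hotter than oak, and green at 84 °C already stood level at its first reading, 20.0 s, so I commit to a tie.

7. The forecast gives 22.9 % for oak, above my cautious figure, then 23.2 % for alder and 23.2 % for maple, with the verdict all alike. In its words: “Cooling maple changes nothing.”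

8. The flasks give 22.9 % for oak, 23.8 % for alder and 23.6 % for maple: all alike.

    substrate + partner → target (k = 49.0 M⁻¹ min⁻¹, Ea = 52.0 kJ mol⁻¹)
    substrate + partner → isomer of the product (k = 140 M⁻¹ min⁻¹, Ea = 50.0 kJ mol⁻¹)
    substrate + partner → second isomer (k = 17.0 M⁻¹ min⁻¹, Ea = 63.0 kJ mol⁻¹)
    (constants at 60 °C)

Apply the share to oak's conversion of 96.1 %: it gives 22.9 %, beside the 22.9 % found. Oak's target stands that low because substrate and partner also go to isomer of the product: with that step taken away, oak holds 65.9 % of target. A neighbour of maple shows what ends the tie: charged with 0.0080 M of partner against 0.020 M of substrate, it can use that much, so the share gives 9.52 %. That neighbour ends with 0 % of its partner and 60.0 % of its substrate left, and its target stands at 9.58 %, which is 14 points below maple.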